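**Remark on the chemistry:** carbonylative ipso termination of the palladium and norbornene relay is treated as an established but less used member of that reaction family; CO is supplied at one atmosphere or below.

## Structural features

Target 15 is a diaryl ether that joins two resorcinol-derived units and has no stereocentre. The first unit is a 1H-isochromen-1-one (ring A benzo, ring B pyranone) with a pentyl chain on C3, a free hydroxyl on C6 and the ether oxygen on C8, next to C8a, which carries the lactone carbonyl C1. The second unit, ring C, is a benzoic acid substituted on five of its six carbons: carboxyl on C1', hydroxyls on C2' and C4', the ether oxygen on C5' and a pentyl chain on C6', so that only C3' carries hydrogen. The fragile groups are the ring C β-resorcylic acid, which can lose carbon dioxide once its phenols are free and it is heated or kept in strong acid, the enol lactone of ring B, which opens with hydroxide, amines or thiolates, and both electron-rich rings, which react with electrophiles and oxidants. The real difficulty is the contiguous array C4'(O)-C5'(OAr)-C6'(pentyl)-C1'(CO2H)-C2'(O). An ether bond made to C5' after C4' and C6' are filled would have to join a doubly ortho-substituted phenol to a ring A carbon that sits beside a carbonyl-bearing carbon. The key step exploits the adjacency of C6' and C1': with iodine on C1', hydrogen on C6' and a methoxy group on C2' as the blocking ortho substituent, a palladium and norbornene relay can place the pentyl chain on C6' and the carboxyl carbon on C1' in one operation. The ether can therefore be made first, on an uncrowded ring C.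

## Logic of the disconnections

15 to 14. The three aryl O-CH3 bonds (on C6, C2' and C4') are cut. Methyl ethers come built into both commercial rings, survive copper, palladium, rhodium, hydroxide and iodide, and are harmless ortho to iodine in step 3, where a benzyl ether on C2' would invite cyclisation of the arylpalladium onto the benzyl ring. The gain is that no phenol has to be handled before the last step. The demand is a Lewis-acid demethylation at or below room temperature that spares the lactone and does not decarboxylate the freed acid.

14 to 13. The O-CH3 bond of the ring C ester is cut. This ester lies between the C2' methoxy group and the C6' pentyl chain, so attack at its carbonyl is blocked and the alkyl-oxygen bond is the accessible one. The cut is placed before the phenols are freed, so that heat is applied while the acid is not yet a β-resorcylic acid. The demand is a soft nucleophile that attacks the methyl group and leaves ring B alone; the lactone has no sp3 carbon-oxygen bond to offer.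

13 to 7 and 11. The C4-C4a and O2-C3 bonds of ring B are cut. The ring A carboxyl directs a metal to its only free ortho position (the future C4a), and 11 supplies C4, C3 and the pentyl chain. Ring B and its side chain are gained in one step from a C-H bond, without a halogen handle on ring A. The demand is that only the ring A carboxyl is free; the ring C carboxyl stays esterified, and it has no ortho hydrogen in any case.

11 to 8 and 9. The bond between the acyl carbon and the ylide carbon is cut, which leads back to 8 and, through 10, to 9. The forward step needs two equivalents of 10, one as nucleophile and one as base.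

7 to 6. The methyl group is put back on the ring A carboxyl. The two esters of 6 differ sharply in hindrance as a direct result of the key step, so no orthogonal protecting group is needed. The demand is hydroxide at mild temperature.

6 to 4 and 5. The C6'-pentyl bond and the C1'-carboxyl bond are cut together; the carboxyl carbon and its methoxy cap come from the two reagents listed under step 3. This removes the two substituents that make ring C crowded and leaves an aryl iodide with one ortho hydrogen. The forward step must alkylate at C6' before it carbonylates at C1', and must palladate a C-H bond that has an aryloxy neighbour.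

4 to 3. The C1'-I bond is cut. C1' is ortho to the C2' methoxy group, para to the C4' methoxy group and unhindered, so an electrophilic iodination should find it. The demand is one equivalent of a mild iodinating agent so that ring A is not touched.

3 to 1 and 2. The bond between the ring A carbon (future C8) and the ether oxygen is cut. The oxygen stays with ring C because 2 is an electron-rich phenol, and the bromine of 1 lies ortho to an ester, which activates it for copper-mediated substitution. Both partners have a single ortho substituent at this stage, which is the point of making the ether first.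

## Other disconnections considered

Alternative 1: ring C is built by a vinylketene benzannulation, cutting C4'-C3', C1'-C2' and C4'-C5'. In the forward step the diazo ketone 8-{[(1E)-2-(diazoacetyl)hept-1-en-1-yl]oxy}-6-methoxy-3-pentyl-1H-isochromen-1-one A1 would be irradiated with ethoxyethyne A2. Wolff rearrangement of A1, [2+2] addition of A2, four-electron ring opening and 6π closure would lead to 8-(4-ethoxy-2-hydroxy-6-pentylphenoxy)-6-methoxy-3-pentyl-1H-isochromen-1-one A3.

- In favour: the regiochemistry of ring C is fixed by the mechanism, no metal is needed, and the ether bond is never formed on a crowded ring.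
- Better than the chosen plan on one point: in A3 the C4' and C2' oxygens emerge differentiated (free hydroxyl and ethyl ether), whereas the chosen plan carries them as identical methyl ethers.
- Against: A3 has hydrogen on C1', so the carboxyl carbon is still missing. It would have to be introduced between the ethoxy group and the pentyl chain, in competition with C3', which is less hindered and ortho to the free phenol.
- Against: the isochromenone in A1 absorbs light in the region needed for the diazo ketone, and its C3-C4 bond could itself add A2 photochemically.
- Against: A1 is a diazo ketone on a vinylogous ester and can only be reached after the isochromenone is complete.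
- Comparison: the pericyclic cascade is at least the equal of the organometallic relay in regiochemical predictability. The chosen plan installs the C6' and C1' substituents together, while this route installs only the first and adds a late carboxylation and two kinds of ether cleavage, so it would be longer.

Alternative 2: rings A and B are made by a hexadehydro-Diels-Alder reaction and the ether by aryne trapping, cutting C4a-C8a, C5-C6 and C8-O. Heating the triyne (3Z)-non-3-en-1-yn-4-yl 5-ethoxypenta-2,4-diynoate A4 with the phenol methyl 3-hydroxy-4,6-dimethoxy-2-pentylbenzoate A5 would give methyl 3-[(6-ethoxy-1-oxo-3-pentyl-1H-isochromen-8-yl)oxy]-4,6-dimethoxy-2-pentylbenzoate A6.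

- In favour: three bonds and two rings form in one reagent-free step, which is better than any single step of the chosen plan in bonds made.
- In favour: the C6 ethoxy group polarises the C7-C8 aryne so that the oxygen of A5 should add at C8.
- Equal to the chosen plan on the ether bond: an aryne is little affected by crowding in the phenol, and the chosen plan avoids the same problem by ordering.
- Against: A5 already contains the C5' oxygen, C6' pentyl and C1' ester array, so the central problem is moved into a building block and not solved.
- Against: A4 combines an ynol ether, a conjugated diynoate and a Z-enol ester of an enyne, all sensitive, and its four-atom ester tether must adopt an unfavourable conformation to cyclise.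
- Against: a hindered phenol must trap the aryne intermolecularly before the aryne reacts in other ways.
- Comparison: A6 would need the same ester and ether cleavages as 13, so the end is no shorter, while the route to A4 and A5 would be longer than steps 1 to 6.

Alternative 3: ring C is made as a cyclohexane-1,3-dione, cutting C1'-C6' and C2'-C3'. An alkoxide base would add dimethyl malonate A8 to the β carbon of the enone methyl 4-methoxy-2-methyl-6-[(2-oxonon-3-en-3-yl)oxy]benzoate A7. Claisen closure of the methyl ketone enolate onto one ester group of A8 would then give methyl 5-[5-methoxy-2-(methoxycarbonyl)-3-methylphenoxy]-2,4-dioxo-6-pentylcyclohexane-1-carboxylate A9 (racemic, all-trans), to be aromatised later.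

- In favour: this is the classical, scalable entry to 6-alkyl-β-resorcylates; A8 is a cheap bulk reagent and no noble metal is needed.
- Equal to the chosen plan: the C6' pentyl chain and the C1' carboxyl arrive in the same step, the carboxyl being carried in by A8.
- Better than the chosen plan: after aromatisation the C2' and C4' oxygens are free phenols, so ring C needs no ether cleavage.
- Against: A7 is an α-aryloxy enone, more hindered and less electrophilic at its β carbon than the enones normally used with A8.
- Against: the dehydrogenation of A9 (halogenation and elimination) would have to spare the electron-rich ring A, and loss of the aryloxy group is a conceivable competing aromatisation.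
- Against: ring A in A9 carries only a methyl group at the future C4a, so the isochromenone would still have to be built by lateral metalation and acylation beside free phenols and a second ester, which calls for extra protection.
- Comparison: the three stereocentres of A9 are of no consequence because they vanish. The polar mechanism is more familiar than the relay of the chosen plan, but more steps would follow the key step.

Key step: step 3

## Route

Step 1
Reactants: 1 methyl 2-bromo-4-methoxybenzoate; 2 2,4-dimethoxyphenol
Product: 3 methyl 2-(2,4-dimethoxyphenoxy)-4-methoxybenzoate
Conditions: CuI (10 mol%), picolinic acid (20 mol%), K3PO4 (2 equiv), DMSO, 90 °C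
Reagents that add atoms: none
Why: Ullmann-type copper-catalysed diaryl ether synthesis; the bromide is activated by its ortho ester, the phenol is electron-rich, and each partner has only one ortho substituent, so the ether bond is made before ring C becomes crowded.

Step 2
Reactants: 3 methyl 2-(2,4-dimethoxyphenoxy)-4-methoxybenzoate
Product: 4 methyl 2-(5-iodo-2,4-dimethoxyphenoxy)-4-methoxybenzoate
Conditions: N-iodosuccinimide (1.05 equiv), CF3CO2H (10 mol%), MeCN, 0 °C to rt
Reagents that add atoms: N-iodosuccinimide, O=C1CCC(=O)N1I
Why: Electrophilic aromatic iodination; C1' is para to the C4' methoxy group, ortho to the C2' methoxy group and unhindered, whereas C3' lies between two methoxy groups, C6' is activated only by the aryloxy oxygen, and ring A is less electron-rich because of its ester.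

Step 3
Reactants: 4 methyl 2-(5-iodo-2,4-dimethoxyphenoxy)-4-methoxybenzoate; 5 1-iodopentane
Product: 6 methyl 4,6-dimethoxy-3-[5-methoxy-2-(methoxycarbonyl)phenoxy]-2-pentylbenzoate
Conditions: Pd(OAc)2 (10 mol%), P(2-furyl)3 (20 mol%), norbornene (2 equiv), Cs2CO3 (3 equiv), 5 (3 equiv), MeOH (10 equiv), CO (1 atm, balloon), MeCN, 80 °C
Reagents that add atoms: carbon monoxide, [C-]#[O+]; methanol, CO
Why: Catellani reaction with carbonylative ipso termination; the closest known reaction type is the ortho-alkylation of ortho-substituted aryl iodides by primary alkyl iodides followed by an ipso termination, alkoxycarbonylation being the less used way to end it. Zerovalent palladium should insert into the C1'-I bond of 4, norbornene should insert into the aryl-palladium bond, and carbonate-assisted palladation of C6'-H should give the five-membered aryl-norbornyl palladacycle. Oxidative addition of 5 would raise this to tetravalent palladium, and reductive elimination would form the C6'-pentyl bond. C1' is then flanked by the C2' methoxy group and the new pentyl chain, so norbornene should be expelled by β-carbon elimination; the arylpalladium left at C1' should take up CO and be cleaved by methanol to the methyl ester, returning zerovalent palladium. No ring is closed and no stereocentre is formed. Site selectivity comes from the substrate alone: the C2' methoxy group blocks one ortho position, C6' holds the only ortho hydrogen, and the C5' ether oxygen acidifies that hydrogen for concerted metalation although it adds bulk. The order of events depends on norbornene, present in excess, inserting faster than CO held at low pressure, and on aroyl-palladium formation being reversible until methanolysis. Ring A, its ester and the three methyl ethers are spectators.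

Step 4
Reactants: 6 methyl 4,6-dimethoxy-3-[5-methoxy-2-(methoxycarbonyl)phenoxy]-2-pentylbenzoate
Product: 7 2-[4,6-dimethoxy-3-(methoxycarbonyl)-2-pentylphenoxy]-4-methoxybenzoic acid
Conditions: LiOH·H2O (3 equiv), THF/MeOH/H2O, 40 °C; then 1 M HCl
Reagents that add atoms: lithium hydroxide, [Li+].[OH-]
Why: Saponification by acyl-oxygen cleavage; the ring A ester has one ortho substituent and should hydrolyse, while the ring C ester, flanked by methoxy and pentyl, is shielded from attack at its carbonyl and should stay.

Step 5
Reactants: 8 hexanoyl chloride; 9 trimethylsulfoxonium iodide
Product: 11 1-[dimethyl(oxo)-λ6-sulfanylidene]heptan-2-one, via dimethylsulfoxonium methylide 10 (not isolated)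
Conditions: 9 (3 equiv), KOtBu (3 equiv), THF, reflux; then 8, 0 °C to rt
Reagents that add atoms: none
Why: C-acylation of a sulfoxonium methylide by an acid chloride; one equivalent of 10 attacks the acyl carbon and a second removes the acidic proton to give the stabilised keto ylide.

Step 6
Reactants: 7 2-[4,6-dimethoxy-3-(methoxycarbonyl)-2-pentylphenoxy]-4-methoxybenzoic acid; 11 1-[dimethyl(oxo)-λ6-sulfanylidene]heptan-2-one
Product: 13 methyl 4,6-dimethoxy-3-[(6-methoxy-1-oxo-3-pentyl-1H-isochromen-8-yl)oxy]-2-pentylbenzoate, via keto acid 12 (not isolated)
Conditions: [Cp*RhCl2]2 (4 mol%), AgSbF6 (16 mol%), NaOAc (30 mol%), ClCH2CH2Cl, 100 °C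
Reagents that add atoms: none
Why: Carboxylate-directed C-H activation and annulation with a sulfoxonium ylide under trivalent rhodium; the carboxylate of 7 should direct rhodation to its only free ortho carbon (future C4a), 11 should lose dimethyl sulfoxide to give a rhodium carbene that inserts, and protonation gives keto acid 12, which closes ring B by cyclodehydration. The ring C ester has no ortho hydrogen and cannot compete.

Step 7
Reactants: 13 methyl 4,6-dimethoxy-3-[(6-methoxy-1-oxo-3-pentyl-1H-isochromen-8-yl)oxy]-2-pentylbenzoate
Product: 14 4,6-dimethoxy-3-[(6-methoxy-1-oxo-3-pentyl-1H-isochromen-8-yl)oxy]-2-pentylbenzoic acid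
Conditions: LiI (8 equiv), pyridine, reflux; then cold 1 M HCl
Reagents that add atoms: none
Why: SN2 dealkylation of a hindered methyl ester by iodide at the methyl carbon, which the crowding around the carbonyl does not affect; the enol lactone has no sp3 carbon-oxygen bond for iodide to attack, and the phenols are still methylated, so the acid formed is not yet prone to decarboxylation.

Step 8
Reactants: 14 4,6-dimethoxy-3-[(6-methoxy-1-oxo-3-pentyl-1H-isochromen-8-yl)oxy]-2-pentylbenzoic acid
Product: 15 4,6-dihydroxy-3-[(6-hydroxy-1-oxo-3-pentyl-1H-isochromen-8-yl)oxy]-2-pentylbenzoic acid
Conditions: BBr3 (10 equiv), CH2Cl2, -78 °C to rt; then H2O, 0 °C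
Reagents that add atoms: none
Why: Lewis-acid cleavage of aryl methyl ethers by boron coordination and bromide attack at methyl; the C2' ether is assisted by chelation to the carboxyl, the diaryl ether and the lactone have no alkyl carbon-oxygen bond to cleave, and the temperature stays at or below rt to protect the freed β-resorcylic acid.

## Compound list

1 | methyl 2-bromo-4-methoxybenzoate | COC(=O)c1ccc(OC)cc1Br | starting material
2 | 2,4-dimethoxyphenol | COc1ccc(O)c(OC)c1 | starting material
3 | methyl 2-(2,4-dimethoxyphenoxy)-4-methoxybenzoate | COC(=O)c1ccc(OC)cc1Oc1ccc(OC)cc1OC | intermediate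
4 | methyl 2-(5-iodo-2,4-dimethoxyphenoxy)-4-methoxybenzoate | COC(=O)c1ccc(OC)cc1Oc1cc(I)c(OC)cc1OC | intermediate
5 | 1-iodopentane | CCCCCI | starting material
6 | methyl 4,6-dimethoxy-3-[5-methoxy-2-(methoxycarbonyl)phenoxy]-2-pentylbenzoate | COC(=O)c1ccc(OC)cc1Oc1c(CCCCC)c(C(=O)OC)c(OC)cc1OC | intermediate
7 | 2-[4,6-dimethoxy-3-(methoxycarbonyl)-2-pentylphenoxy]-4-methoxybenzoic acid | OC(=O)c1ccc(OC)cc1Oc1c(CCCCC)c(C(=O)OC)c(OC)cc1OC | intermediate
8 | hexanoyl chloride | CCCCCC(Cl)=O | starting material
9 | trimethylsulfoxonium iodide | C[S+](C)(C)=O.[I-] | starting material
10 | dimethylsulfoxonium methylide | [CH2-][S+](C)(C)=O | intermediate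
11 | 1-[dimethyl(oxo)-λ6-sulfanylidene]heptan-2-one | CCCCCC(=O)C=S(C)(C)=O | intermediate
12 | 2-[4,6-dimethoxy-3-(methoxycarbonyl)-2-pentylphenoxy]-4-methoxy-6-(2-oxoheptyl)benzoic acid | CCCCCC(=O)Cc1cc(OC)cc(Oc2c(CCCCC)c(C(=O)OC)c(OC)cc2OC)c1C(=O)O | intermediate
13 | methyl 4,6-dimethoxy-3-[(6-methoxy-1-oxo-3-pentyl-1H-isochromen-8-yl)oxy]-2-pentylbenzoate | CCCCCc1cc2cc(OC)cc(Oc3c(CCCCC)c(C(=O)OC)c(OC)cc3OC)c2c(=O)o1 | intermediate
14 | 4,6-dimethoxy-3-[(6-methoxy-1-oxo-3-pentyl-1H-isochromen-8-yl)oxy]-2-pentylbenzoic acid | CCCCCc1cc2cc(OC)cc(Oc3c(CCCCC)c(C(=O)O)c(OC)cc3OC)c2c(=O)o1 | intermediate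
15 | 4,6-dihydroxy-3-[(6-hydroxy-1-oxo-3-pentyl-1H-isochromen-8-yl)oxy]-2-pentylbenzoic acid | CCCCCc1cc2cc(O)cc(Oc3c(O)cc(O)c(C(=O)O)c3CCCCC)c2c(=O)o1 | target

## Step count and least certain steps

Total step count: 8. Longest linear sequence: 7 (steps 1, 2, 3, 4, 6, 7, 8); step 5 is a one-step side branch.

Step 3 (key step). The most likely failure is capture of CO too early. The first arylpalladium could be carbonylated before norbornene inserts. More seriously, the norbornylpalladium species could be carbonylated before the C6'-H bond is palladated, because that palladation is slowed by the aryloxy group beside it. Loss of 5 to methoxide is a lesser drain. The fallback separates the two bond formations. It sets out from 4 and 5 and runs the same relay without CO, ending it with a Heck reaction with methyl acrylate (Pd(OAc)2, P(2-furyl)3, norbornene, Cs2CO3, MeCN, 90 °C), the best-established termination. This should give methyl (2E)-3-{4,6-dimethoxy-3-[5-methoxy-2-(methoxycarbonyl)phenoxy]-2-pentylphenyl}prop-2-enoate F1. Cleavage of the alkene with catalytic OsO4 and NaIO4 would give methyl 2-(3-formyl-4,6-dimethoxy-2-pentylphenoxy)-4-methoxybenzoate F2. Pinnick oxidation (NaClO2, NaH2PO4, 2-methylbut-2-ene) would give 4,6-dimethoxy-3-[5-methoxy-2-(methoxycarbonyl)phenoxy]-2-pentylbenzoic acid F3. O-Methylation of its carboxylate (MeI, K2CO3, DMF) returns to the route at 6.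

Step 6. The ylide is basic, so protonation by the carboxylic acid and O-alkylation of the carboxylate could outrun C-H rhodation, which may be slow for an electron-rich acid twisted by its ortho aryloxy group. Incomplete lactonisation of 12 is a lesser concern, since brief acid treatment would complete it. The fallback avoids ylide and carbene chemistry. It sets out from 7 and uses an oxidative annulation with hept-1-en-2-yl acetate F4, made by Markovnikov addition of acetic acid to hept-1-yne under [RuCl2(p-cymene)]2 catalysis. With [Cp*RhCl2]2 and Cu(OAc)2 as oxidant in toluene at 120 °C, alkene insertion and lactonisation with loss of acetic acid should lead directly to 13.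

Step 7. At the temperature needed for iodide to dealkylate the ester, the enol lactone may be opened by traces of hydroxide or by prolonged heating in pyridine, and the C6 methoxy group, para to the lactone carbonyl, may begin to cleave and give mixtures. The fallback moves the ester cleavage to a stage where no lactone exists. It sets out from 6 and cleaves both esters with KOH in wet DMSO at 110 °C to give 3-(2-carboxy-5-methoxyphenoxy)-4,6-dimethoxy-2-pentylbenzoic acid F5. Annulation of F5 with 11 under the conditions of step 6 should then give 14, because only the ring A carboxyl has an ortho hydrogen. The price is a second free carboxyl in the rhodium step, which is why this is not the first choice.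

Step 8. The non-chelated C6 methoxy group needs hours at rt, and during that time the freed β-resorcylic acid sits in HBr and boron Lewis acid, so protodecarboxylation at C1' is the main danger; incomplete cleavage is the other. The fallback keeps the carboxyl masked during the acidic step. It sets out from 13, and BBr3 in CH2Cl2 from -78 to 0 °C should give methyl 4,6-dihydroxy-3-[(6-hydroxy-1-oxo-3-pentyl-1H-isochromen-8-yl)oxy]-2-pentylbenzoate F6 with the ester intact. LiI in refluxing ethyl acetate would then remove the ester methyl group under neutral conditions and give 15 as its lithium salt, released by cold dilute acid.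

## Further compounds

F1 | step 3 | methyl (2E)-3-{4,6-dimethoxy-3-[5-methoxy-2-(methoxycarbonyl)phenoxy]-2-pentylphenyl}prop-2-enoate | COC(=O)/C=C/c1c(CCCCC)c(Oc2cc(OC)ccc2C(=O)OC)c(OC)cc1OC
F2 | step 3 | methyl 2-(3-formyl-4,6-dimethoxy-2-pentylphenoxy)-4-methoxybenzoate | COC(=O)c1ccc(OC)cc1Oc1c(CCCCC)c(C=O)c(OC)cc1OC
F3 | step 3 | 4,6-dimethoxy-3-[5-methoxy-2-(methoxycarbonyl)phenoxy]-2-pentylbenzoic acid | COC(=O)c1ccc(OC)cc1Oc1c(CCCCC)c(C(=O)O)c(OC)cc1OC
F4 | step 6 | hept-1-en-2-yl acetate | CCCCCC(=C)OC(C)=O
F5 | step 7 | 3-(2-carboxy-5-methoxyphenoxy)-4,6-dimethoxy-2-pentylbenzoic acid | OC(=O)c1ccc(OC)cc1Oc1c(CCCCC)c(C(=O)O)c(OC)cc1OC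
F6 | step 8 | methyl 4,6-dihydroxy-3-[(6-hydroxy-1-oxo-3-pentyl-1H-isochromen-8-yl)oxy]-2-pentylbenzoate | CCCCCc1cc2cc(O)cc(Oc3c(CCCCC)c(C(=O)OC)c(O)cc3O)c2c(=O)o1
A1 | alternative 1 | 8-{[(1E)-2-(diazoacetyl)hept-1-en-1-yl]oxy}-6-methoxy-3-pentyl-1H-isochromen-1-one | O=C(C=[N+]=[N-])/C(CCCCC)=C/Oc1cc(OC)cc2cc(CCCCC)oc(=O)c12
A2 | alternative 1 | ethoxyethyne | CCOC#C
A3 | alternative 1 | 8-(4-ethoxy-2-hydroxy-6-pentylphenoxy)-6-methoxy-3-pentyl-1H-isochromen-1-one | CCOc1cc(O)c(Oc2cc(OC)cc3cc(CCCCC)oc(=O)c23)c(CCCCC)c1
A4 | alternative 2 | (3Z)-non-3-en-1-yn-4-yl 5-ethoxypenta-2,4-diynoate | CCOC#CC#CC(=O)O/C(CCCCC)=C\C#C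
A5 | alternative 2 | methyl 3-hydroxy-4,6-dimethoxy-2-pentylbenzoate | COC(=O)c1c(CCCCC)c(O)c(OC)cc1OC
A6 | alternative 2 | methyl 3-[(6-ethoxy-1-oxo-3-pentyl-1H-isochromen-8-yl)oxy]-4,6-dimethoxy-2-pentylbenzoate | CCCCCc1cc2cc(OCC)cc(Oc3c(OC)cc(OC)c(C(=O)OC)c3CCCCC)c2c(=O)o1
A7 | alternative 3 | methyl 4-methoxy-2-methyl-6-[(2-oxonon-3-en-3-yl)oxy]benzoate (alkene geometry not specified) | CCCCCC=C(Oc1cc(OC)cc(C)c1C(=O)OC)C(C)=O
A8 | alternative 3 | dimethyl malonate | COC(=O)CC(=O)OC
A9 | alternative 3 | methyl 5-[5-methoxy-2-(methoxycarbonyl)-3-methylphenoxy]-2,4-dioxo-6-pentylcyclohexane-1-carboxylate (racemic, all-trans, one enantiomer drawn) | CCCCC[C@@H]1[C@@H](Oc2cc(OC)cc(C)c2C(=O)OC)C(=O)CC(=O)[C@H]1C(=O)OC
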